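**Retrosynthetic overview**
1. Target 19 ⇐ last step: 1,3-oxygen-shift ring expansion of the vinyl oxirane in (9Z)-5,6-epoxide 18 to the 2,5-dihydrofuran; this sets C8.
2. 18 ⇐ Suzuki coupling (C8–C9) of epoxy vinylboronate 10 with (Z)-2-iodoalkene 17; this fixes 7E and 9Z.
3. 17 ⇐ α-iodoethylidene Wittig on C14 hydroxy-aldehyde 16 ⇐ Stille union of two halves (13→15 and 14), both made from (E)-pent-2-en-4-yn-1-ol (the C10–C10′ segment is C2-symmetric).
4. 10 ⇐ boron-Wittig on epoxy aldehyde 9 ⇐ Sharpless epoxidation of diol 7 ⇐ enzymatic reduction of keto ester 5 ⇐ annulation of mesityl oxide with methyl acetoacetate.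
5. Ring order: cyclohexene (step 1) → oxirane (step 5) → dihydrofuran by ring expansion (step 13).

Assumption: the SMILES is read literally, so C9=C10 is Z (C19 methyl trans to C11), all other chain double bonds are E, and the stereocentres are 3S,5R,8R; locants in the text use carotenoid numbering (C1 = CMe2, C3 = CHOH, C5 = C(Me)–O, C6 = ring carbon bearing the chain, C8 = O–CH).

**Step 1**
Reactants: 1 mesityl oxide (4-methylpent-3-en-2-one); 2 methyl acetoacetate
Product: 3 methyl 2,6,6-trimethyl-4-oxocyclohex-2-ene-1-carboxylate (racemic)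
Conditions: ZnCl2 (20 mol %), heptane–toluene, reflux, Dean–Stark
Reagents that add atoms: none
Why: Lewis-acid-promoted Michael addition of the acetoacetate to mesityl oxide followed by intramolecular aldol condensation (Robinson-type annulation) gives the trimethylcyclohexenone ester; its single stereocentre becomes sp2 in step 2, so no control is needed.

**Step 2**
Reactants: 3 methyl 2,6,6-trimethyl-4-oxocyclohex-2-ene-1-carboxylate
Product: 5 methyl 2,6,6-trimethyl-4-oxocyclohex-1-ene-1-carboxylate, via potassium dienolate 4 (not isolated)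
Conditions: KOtBu (1.05 equiv), THF, 0 °C; inverse quench into AcOH/THF, −78 °C
Reagents that add atoms: none
Why: Deconjugative protonation: the thermodynamic, fully conjugated dienolate is protonated kinetically at the carbon α to the ketone (the site where Hagemann-type anions are alkylated), which moves the double bond into the ring position conjugated with the ester and gives an achiral ketone.

**Step 3**
Reactants: 5 methyl 2,6,6-trimethyl-4-oxocyclohex-1-ene-1-carboxylate
Product: 6 methyl (4R)-4-hydroxy-2,6,6-trimethylcyclohex-1-ene-1-carboxylate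
Conditions: (R)-selective ketoreductase (KRED), NADP+ (cat.), i-PrOH, phosphate buffer pH 7, 30 °C
Reagents that add atoms: none
Why: Biocatalytic asymmetric ketone reduction with isopropanol recycling; the enzyme pocket distinguishes the CH2–C(sp2) flank from the CH2–CMe2 flank and delivers hydride to one face to set the (R)-carbinol (C3), and the neutral medium avoids re-conjugation of the β,γ-unsaturated ketone.

**Step 4**
Reactants: 6 methyl (4R)-4-hydroxy-2,6,6-trimethylcyclohex-1-ene-1-carboxylate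
Product: 7 (1R)-4-(hydroxymethyl)-3,5,5-trimethylcyclohex-3-en-1-ol
Conditions: LiAlH4, Et2O, 0 °C
Reagents that add atoms: none
Why: Hydride 1,2-reduction of the hindered tetrasubstituted enoate gives the allylic alcohol needed for directed epoxidation; the carbinol centre is untouched.

**Step 5**
Reactants: 7 (1R)-4-(hydroxymethyl)-3,5,5-trimethylcyclohex-3-en-1-ol
Product: 8 (1R,3S,6R)-6-(hydroxymethyl)-1,5,5-trimethyl-7-oxabicyclo[4.1.0]heptan-3-ol
Conditions: Ti(OiPr)4 (0.3 equiv), D-(−)-diethyl tartrate (0.36 equiv), t-BuOOH, 4 Å MS, CH2Cl2, −20 °C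
Reagents that add atoms: tert-butyl hydroperoxide, CC(C)(C)OO
Why: Sharpless asymmetric epoxidation: only the primary allylic hydroxyl delivers the titanium-bound peroxide to the tetrasubstituted olefin, and with D-(−)-tartrate (reagent control) the oxygen enters on the face anti to the ring hydroxyl, setting both oxirane carbons (C5 R); the remote secondary hydroxyl is a spectator ligand.

**Step 6**
Reactants: 8 (1R,3S,6R)-6-(hydroxymethyl)-1,5,5-trimethyl-7-oxabicyclo[4.1.0]heptan-3-ol
Product: 9 (1S,4S,6R)-4-hydroxy-2,2,6-trimethyl-7-oxabicyclo[4.1.0]heptane-1-carbaldehyde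
Conditions: TEMPO (10 mol %), PhI(OAc)2, CH2Cl2, rt
Reagents that add atoms: none
Why: Oxoammonium (TEMPO) oxidation is selective for the primary over the secondary alcohol and is non-acidic, and the α-quaternary epoxy aldehyde cannot enolise.

**Step 7**
Reactants: 9 (1S,4S,6R)-4-hydroxy-2,2,6-trimethyl-7-oxabicyclo[4.1.0]heptane-1-carbaldehyde
Product: 10 (1R,3S,6S)-1,5,5-trimethyl-6-[(E)-2-(4,4,5,5-tetramethyl-1,3,2-dioxaborolan-2-yl)ethenyl]-7-oxabicyclo[4.1.0]heptan-3-ol
Conditions: CH2(Bpin)2, lithium 2,2,6,6-tetramethylpiperidide (2.3 equiv each), THF, 0 °C; then 9, −78 °C → rt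
Reagents that add atoms: bis(4,4,5,5-tetramethyl-1,3,2-dioxaborolan-2-yl)methane, CC1(C)OB(CB2OC(C)(C)C(C)(C)O2)OC1(C)C
Why: Boron-Wittig olefination: addition of the lithiated gem-diboronate to the aldehyde and syn B–O elimination gives the E-vinylboronate (7E) under purely basic conditions that spare the tetrasubstituted oxirane; the extra equivalent covers the free hydroxyl.

**Step 8**
Reactants: 11 (E)-pent-2-en-4-yn-1-ol
Product: 13 (2E,4E)-5-iodo-4-methylpenta-2,4-dien-1-ol, via alkenylalane 12 (not isolated)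
Conditions: Me3Al (3 equiv), Cp2ZrCl2 (0.3 equiv), CH2Cl2, 0 °C → rt; then I2, THF, −30 °C
Reagents that add atoms: trimethylaluminium, C[Al](C)C; iodine, II
Why: Negishi zirconium-catalysed syn-methylalumination of the terminal alkyne puts methyl on the internal carbon, and iodinolysis with retention gives the E-trisubstituted vinyl iodide (the future 13E and 13′E geometry).

**Step 9**
Reactants: 13 (2E,4E)-5-iodo-4-methylpenta-2,4-dien-1-ol
Product: 14 (2E,4E,6E)-4-methyl-7-(tributylstannyl)hepta-2,4,6-trien-1-ol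
Conditions: (E)-Bu3SnCH=CHSnBu3 (3 equiv), PdCl2(MeCN)2 (3 mol %), DMF, rt
Reagents that add atoms: (E)-1,2-bis(tributylstannyl)ethene, CCCC[Sn](CCCC)(CCCC)/C=C/[Sn](CCCC)(CCCC)CCCC
Why: Stille mono-coupling with excess distannane proceeds with retention at both sp2 carbons and installs the central E-CH=CH unit as a trienylstannane.

**Step 10**
Reactants: 13 (2E,4E)-5-iodo-4-methylpenta-2,4-dien-1-ol; 14 (2E,4E,6E)-4-methyl-7-(tributylstannyl)hepta-2,4,6-trien-1-ol
Product: 16 (2E,4E,6E,8E,10E)-12-hydroxy-4,9-dimethyldodeca-2,4,6,8,10-pentaenal, via iododienal 15 (not isolated)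
Conditions: MnO2, CH2Cl2, rt, filter; then 14, PdCl2(MeCN)2 (5 mol %), DMF, rt, dark
Reagents that add atoms: none
Why: Allylic oxidation with MnO2 gives the labile iododienal, which is used crude in a Stille coupling (retention at both alkenes); oxidising one half before the union desymmetrises the C2-symmetric C14 chain without a statistical step.

**Step 11**
Reactants: 16 (2E,4E,6E,8E,10E)-12-hydroxy-4,9-dimethyldodeca-2,4,6,8,10-pentaenal
Product: 17 (2E,4E,6E,8E,10E,12Z)-13-iodo-4,9-dimethyltetradeca-2,4,6,8,10,12-hexaen-1-ol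
Conditions: [Ph3PEt]I, n-BuLi, THF; I2, −78 °C; NaN(SiMe3)2, −20 °C; then 16, −78 °C (2.2 equiv ylide)
Reagents that add atoms: ethyltriphenylphosphonium iodide, CC[P+](c1ccccc1)(c1ccccc1)c1ccccc1.[I-]; iodine, II
Why: Stork–Zhao-type Wittig olefination with the α-iodoethylidene ylide gives the (Z)-2-iodoalkene (iodine cis to the polyene chain), which fixes the later 9Z geometry; the excess ylide covers the free hydroxyl.

**Step 12**
Reactants: 10 (1R,3S,6S)-1,5,5-trimethyl-6-[(E)-2-(4,4,5,5-tetramethyl-1,3,2-dioxaborolan-2-yl)ethenyl]-7-oxabicyclo[4.1.0]heptan-3-ol; 17 (2E,4E,6E,8E,10E,12Z)-13-iodo-4,9-dimethyltetradeca-2,4,6,8,10,12-hexaen-1-ol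
Product: 18 (1R,3S,6S)-6-[(1E,3Z,5E,7E,9E,11E,13E)-15-hydroxy-3,7,12-trimethylpentadeca-1,3,5,7,9,11,13-heptaen-1-yl]-1,5,5-trimethyl-7-oxabicyclo[4.1.0]heptan-3-ol, i.e. (3S,5R,6S,9Z)-5,6-epoxy-5,6-dihydro-10′-apo-β-carotene-3,10′-diol
Conditions: Pd(PPh3)4 (10 mol %), TlOEt, THF–H2O, rt, dark
Reagents that add atoms: none
Why: Suzuki–Miyaura coupling proceeds with retention at both partners (7E from the boronate, 9Z from the iodide); thallium ethoxide makes it fast at room temperature, so the Z-iodide does not isomerise and oxidative addition to the vinyl iodide outruns ionisation of the hindered vinyl oxirane.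

**Step 13**
Reactants: 18 (3S,5R,6S,9Z)-5,6-epoxy-5,6-dihydro-10′-apo-β-carotene-3,10′-diol
Product: 19 (2R,6S,7aR)-2-[(2Z,4E,6E,8E,10E,12E)-14-hydroxy-6,11-dimethyltetradeca-2,4,6,8,10,12-hexaen-2-yl]-4,4,7a-trimethyl-2,4,5,6,7,7a-hexahydro-1-benzofuran-6-ol, i.e. (3S,5R,8R,9Z)-5,8-epoxy-5,8-dihydro-10′-apo-β-carotene-3,10′-diol
Conditions: (R)-TRIP [(R)-3,3′-bis(2,4,6-triisopropylphenyl)-1,1′-binaphthyl-2,2′-diyl hydrogen phosphate] (5 mol %), 4 Å MS, toluene–CH2Cl2, −40 °C, dark
Reagents that add atoms: none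
Why: Proposed new method: a confined chiral phosphoric acid turns the classical stereorandom acid-induced epoxide→furanoid rearrangement into a kinetically controlled suprafacial SN2′-type ring expansion of the vinyl oxirane: the P–OH hydrogen-bonds to the oxirane oxygen, the C6–O bond lengthens while the phosphoryl oxygen pairs with the developing C6–C7–C8 allyl cation on the same face, and the C5-bound oxygen swings onto C8 on the face it left before the C7–C8 bond can rotate, so with the 7E olefin the side chain ends up cis to C4 and trans to the C5 methyl (8R), C5 is retained and the 9Z bond is not scrambled, while 5 mol % of a weak acid in a non-polar medium at −40 °C is too mild to re-ionise the product ether (the process that equilibrates C8 under mineral acid); closest known reactions are the mineral-acid 5,6-epoxide→5,8-furanoid rearrangement of carotenoids (8R/8S mixtures), the copper-catalysed vinyl oxirane→2,5-dihydrofuran ring expansion and chiral phosphoric acid ion-pair catalysis of epoxide openings.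

**Compound list**
1 | mesityl oxide (4-methylpent-3-en-2-one) | CC(=O)C=C(C)C | starting material
2 | methyl acetoacetate | COC(=O)CC(C)=O | starting material
3 | methyl 2,6,6-trimethyl-4-oxocyclohex-2-ene-1-carboxylate (racemic) | COC(=O)C1C(C)=CC(=O)CC1(C)C | intermediate
4 | potassium 4-(methoxycarbonyl)-3,5,5-trimethylcyclohexa-1,3-dien-1-olate | [K+].COC(=O)C1=C(C)C=C([O-])CC1(C)C | intermediate (not isolated)
5 | methyl 2,6,6-trimethyl-4-oxocyclohex-1-ene-1-carboxylate | COC(=O)C1=C(C)CC(=O)CC1(C)C | intermediate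
6 | methyl (4R)-4-hydroxy-2,6,6-trimethylcyclohex-1-ene-1-carboxylate | COC(=O)C1=C(C)C[C@@H](O)CC1(C)C | intermediate
7 | (1R)-4-(hydroxymethyl)-3,5,5-trimethylcyclohex-3-en-1-ol | OCC1=C(C)C[C@@H](O)CC1(C)C | intermediate
8 | (1R,3S,6R)-6-(hydroxymethyl)-1,5,5-trimethyl-7-oxabicyclo[4.1.0]heptan-3-ol (oxirane anti to the 3-OH) | OC[C@]12C(C)(C)C[C@H](O)C[C@@]1(C)O2 | intermediate
9 | (1S,4S,6R)-4-hydroxy-2,2,6-trimethyl-7-oxabicyclo[4.1.0]heptane-1-carbaldehyde | O=C[C@]12C(C)(C)C[C@H](O)C[C@@]1(C)O2 | intermediate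
10 | (1R,3S,6S)-1,5,5-trimethyl-6-[(E)-2-(4,4,5,5-tetramethyl-1,3,2-dioxaborolan-2-yl)ethenyl]-7-oxabicyclo[4.1.0]heptan-3-ol | CC1(C)OB(/C=C/[C@]23C(C)(C)C[C@H](O)C[C@@]2(C)O3)OC1(C)C | intermediate
11 | (E)-pent-2-en-4-yn-1-ol | OC/C=C/C#C | starting material
12 | dimethyl{(1E,3E)-5-[(dimethylalumanyl)oxy]-2-methylpenta-1,3-dien-1-yl}alumane | C[Al](C)OC/C=C/C(C)=C/[Al](C)C | intermediate (not isolated)
13 | (2E,4E)-5-iodo-4-methylpenta-2,4-dien-1-ol | OC/C=C/C(C)=C/I | intermediate
14 | (2E,4E,6E)-4-methyl-7-(tributylstannyl)hepta-2,4,6-trien-1-ol | OC/C=C/C(C)=C/C=C/[Sn](CCCC)(CCCC)CCCC | intermediate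
15 | (2E,4E)-5-iodo-4-methylpenta-2,4-dienal | O=C/C=C/C(C)=C/I | intermediate (not isolated)
16 | (2E,4E,6E,8E,10E)-12-hydroxy-4,9-dimethyldodeca-2,4,6,8,10-pentaenal | O=C/C=C/C(C)=C/C=C/C=C(C)/C=C/CO | intermediate
17 | (2E,4E,6E,8E,10E,12Z)-13-iodo-4,9-dimethyltetradeca-2,4,6,8,10,12-hexaen-1-ol | OC/C=C/C(C)=C/C=C/C=C(C)/C=C/C=C(C)\I | intermediate
18 | (3S,5R,6S,9Z)-5,6-epoxy-5,6-dihydro-10′-apo-β-carotene-3,10′-diol | OC/C=C/C(C)=C/C=C/C=C(C)/C=C/C=C(C)\C=C\[C@]12C(C)(C)C[C@H](O)C[C@@]1(C)O2 | intermediate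
19 | (3S,5R,8R,9Z)-5,8-epoxy-5,8-dihydro-10′-apo-β-carotene-3,10′-diol | C/C(=C/C=C/C(C)=C/C=C/C=C(C)/C=C/CO)[C@H]1C=C2C(C)(C)C[C@H](O)C[C@@]2(C)O1 | target

**Totals and risks**
Total steps: 13. Longest linear sequence: 9 (steps 1–7, 12, 13).

Step 13 (new method). The risks are an 8R/8S mixture if the ion pair loosens, leakage of 9Z to 9E, and ionisation of the allylic C10′ alcohol. Fallback with known chemistry, setting out from 18 and returning at 19: treat 18 with very dilute HCl in CHCl3 at 0 °C (the classical epoxide–furanoid rearrangement), which gives 19 together with its C8 epimer (3S,5R,8S,9Z)-5,8-epoxy-5,8-dihydro-10′-apo-β-carotene-3,10′-diol F8; the two epimers are separated by semi-preparative HPLC and F8 is re-equilibrated under the same acid and recycled.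

Step 11 (α-iodoethylidene Wittig on a polyenal with a free hydroxyl). Moderate yield and erosion of Z selectivity are the usual problems. Fallback, setting out from boronate 10 (stannane 14 is also used) and returning at 18: but-2-yn-1-ol (CC#CCO) is hydroaluminated with NaAlH2(OCH2CH2OMe)2 and iodinated to (2Z)-3-iodobut-2-en-1-ol F2; Suzuki coupling of F2 with 10 (Pd(PPh3)4, TlOEt) gives (2Z,4E)-5-[(1S,4S,6R)-4-hydroxy-2,2,6-trimethyl-7-oxabicyclo[4.1.0]heptan-1-yl]-3-methylpenta-2,4-dien-1-ol F3, which MnO2 oxidises to xanthoxin F4. In parallel prop-2-yn-1-ol (C#CCO) is carboaluminated and iodinated (Me3Al, Cp2ZrCl2; I2) to (2E)-3-iodo-2-methylprop-2-en-1-ol F5 and converted with P(OEt)3/ZnI2 into diethyl [(2E)-3-iodo-2-methylprop-2-en-1-yl]phosphonate F6. Horner–Wadsworth–Emmons reaction of F6 with F4 (NaN(SiMe3)2, THF, −78 °C) gives (1R,3S,6S)-6-[(1E,3Z,5E,7E)-8-iodo-3,7-dimethylocta-1,3,5,7-tetraen-1-yl]-1,5,5-trimethyl-7-oxabicyclo[4.1.0]heptan-3-ol F7, and Stille coupling of F7 with 14 (Pd2(dba)3, AsPh3, DMF, rt) gives 18.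

Step 2 (kinetic deconjugative protonation). The β,γ-unsaturated ketone 5 may be contaminated with 3 or revert to it on handling. Fallback, setting out from 3 and returning at 5: acetalisation with ethylene glycol (TsOH, benzene, Dean–Stark), which moves the double bond into conjugation with the ester under thermodynamic control, gives methyl 7,9,9-trimethyl-1,4-dioxaspiro[4.5]dec-7-ene-8-carboxylate F1; brief mild hydrolysis (pyridinium tosylate, acetone–water, rt) releases 5, which is taken directly into step 3.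

**Further compounds**
F1 | step 2 | methyl 7,9,9-trimethyl-1,4-dioxaspiro[4.5]dec-7-ene-8-carboxylate | COC(=O)C1=C(C)CC2(CC1(C)C)OCCO2
F2 | step 11 | (2Z)-3-iodobut-2-en-1-ol | OC/C=C(C)\I
F3 | step 11 | (2Z,4E)-5-[(1S,4S,6R)-4-hydroxy-2,2,6-trimethyl-7-oxabicyclo[4.1.0]heptan-1-yl]-3-methylpenta-2,4-dien-1-ol | OC/C=C(C)\C=C\[C@]12C(C)(C)C[C@H](O)C[C@@]1(C)O2
F4 | step 11 | xanthoxin, (2Z,4E)-5-[(1S,4S,6R)-4-hydroxy-2,2,6-trimethyl-7-oxabicyclo[4.1.0]heptan-1-yl]-3-methylpenta-2,4-dienal | O=C/C=C(C)\C=C\[C@]12C(C)(C)C[C@H](O)C[C@@]1(C)O2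
F5 | step 11 | (2E)-3-iodo-2-methylprop-2-en-1-ol | OC/C(C)=C/I
F6 | step 11 | diethyl [(2E)-3-iodo-2-methylprop-2-en-1-yl]phosphonate | CCOP(=O)(OCC)C/C(C)=C/I
F7 | step 11 | (1R,3S,6S)-6-[(1E,3Z,5E,7E)-8-iodo-3,7-dimethylocta-1,3,5,7-tetraen-1-yl]-1,5,5-trimethyl-7-oxabicyclo[4.1.0]heptan-3-ol | I/C=C(C)/C=C/C=C(C)\C=C\[C@]12C(C)(C)C[C@H](O)C[C@@]1(C)O2
F8 | step 13 | (3S,5R,8S,9Z)-5,8-epoxy-5,8-dihydro-10′-apo-β-carotene-3,10′-diol | C/C(=C/C=C/C(C)=C/C=C/C=C(C)/C=C/CO)[C@@H]1C=C2C(C)(C)C[C@H](O)C[C@@]2(C)O1
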